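## Structural features

The target joins a sesquiterpene to a phloroglucinol. A trans-fused decalin (eudesmane numbering: ring A = C1–C5 and C10, ring B = C5–C10, C11 = carbinol carbon on C7) carries on C1 an exocyclic benzylic carbon Cα, which bears an isobutyl group and a 3,5-diformyl-2,4,6-trihydroxyphenyl ring. Five of the six stereocentres are contiguous (Cα, C1, the quaternary C10 with its angular methyl, C5 and the tertiary carbinol C4); the sixth, C7, lies across ring B. With β defined as the face of the angular methyl, the C1 side chain, the axial C4 hydroxyl and the equatorial C7 2-hydroxypropan-2-yl group are all β, and H5 is α. The two tertiary alcohols ionise or dehydrate in acid (the axial C4–OH most easily). The hexasubstituted diformylphloroglucinol is acidic, chelating and sensitive to oxidants and electrophilic halogen, and the Cα–aryl carbon ionises readily while the ring is electron-rich. The real difficulty is the quaternary C10 wedged between C1 and C5, the acyclic Cα next to it, and the need to reconcile arene chemistry (formylation, ether cleavage) with acid-labile carbinols. The key step uses the fact that in ring A the C1 substituent and the C10 methyl are cis on neighbouring carbons, C5–C10 is a trans fusion and C3–C4 can be an alkene. Ring A is therefore the cyclohexene of a [4+2] addition between a C1=C10 dienophile and a C2=C3–C4=C5 diene, with C6–C9 of ring B as tether and C7 as controlling centre.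

## Logic of the disconnections

31 ⇒ 30 ⇒ 29. The three phenolic O–CH3 bonds and then the C11 O–Si bond are cut. The free triphenol dialdehyde would not survive organolithium or cation chemistry, so it is unmasked last. This lets every earlier step run on a neutral arene and an ether. The forward dealkylation must be nucleophilic and non-acidic, because C4–OH and C11–OH are tertiary.

29 ⇒ 26 ⇒ 24. The two aryl C–CHO bonds are cut one after the other. Each ring CH of 24 lies between two methoxy groups, the best site for directed lithiation, and this avoids acidic formylation. The arene simplifies to a symmetric trimethoxyphenyl group. The second metalation must tolerate the first formyl group, which calls for transient masking.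

24 ⇒ 23 ⇒ 20 ⇒ 17 + 18 + 21. The Cα–CH2 bond and the Cα–aryl bond are cut. Cα is benzylic to a ring that stabilises a cation exceptionally well, so the C–C bond can come from cation capture and the C–aryl bond from carbonyl addition. The side chain then derives from three commercial pieces, and Cα is controlled by C1 and C10. The forward step must attack one face of cation 22, and 17 must already hold C1 correctly.

17 ⇒ 16 ⇒ 14. The C4–O bond and a C3–H bond are cut, which reveals a C3=C4 alkene. Markovnikov, trans-diaxial hydration of that alkene gives exactly the axial C4–OH cis to the angular methyl. It is placed before the arene arrives, so the alkene is the only π-nucleophile present. One stereocentre is removed and the cyclohexene retron appears. The forward step needs electrophile on the α face and water on the β face.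

14 ⇒ 13. The bonds C1–C2 and C5–C10 are cut; both rings open and three stereocentres (C1, C5, C10) disappear. What remains is a linear trienal with one stereocentre. The forward step must be endo-selective and face-selective.

13 ⇒ 12 ⇒ 11 ⇒ 8 + 9. The C1=C10 double bond is cut (C10 from the ketone of 8, C1 and the formyl carbon from 9). The enal is reached through the ester oxidation level because olefination of the ketone is most E-selective there. The E geometry is the demand, since it becomes the C1/C10 relationship.

8 ⇒ 7 ⇒ 5 + 6. The C2=C3 and then the C4=C5 double bonds of the diene are cut. Both olefinations must choose an aldehyde over the methyl ketone, and the trisubstituted alkene must be E.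

5 ⇒ 3 ⇒ 2 ⇒ 1. The carbonyl carbons C5 and C10 are reconnected as a ring C=C, then the O–Si and C11–O bonds are cut. The chiral pool supplies C7. The oxygen on C11 is installed first, so that 3 has a single alkene to cleave and no hydration is needed later beside the diene and enal.

## Other disconnections considered

Alternative 1: The cut runs through the arene at C2'–C3' and C5'–C6'. C1', C2' and C6' would come from a malonyl unit on Cα (malonyl dichloride A2) and C3'–C5' from dimethyl 3-oxopentanedioate A3. Forward, the magnesium enolate of A3 (MgCl2, Et3N) would be C-acylated twice by A2, and ring closure with enolisation would give phloroglucinol diester A1.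
- In favour: the phenols are born free, so the triple O-demethylation that ends the chosen route is avoided. On this point the alternative is the better plan. The arene construction is also convergent.
- Against: A2 is a monosubstituted malonyl chloride with an acidic α-hydrogen and a very bulky substituent. Ketene formation, O-acylation and closure through oxygen instead of carbon are the expected competitors.
- Against: the two esters of A1 must become aldehydes beside three free phenols. That needs either phenol protection, which brings the deprotection problem back, or a reduction–oxidation detour at two hindered positions.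
- Against: Cα would have to be set on a hindered malonate with no aryl group to steer it, and both carbinols must survive acid chloride formation as silyl ethers.
- Comparison: mechanistically it is a polar condensation with several ambident partners, against one pericyclic step plus predictable aryllithium chemistry. In step count it is judged longer, because the decalin still has to be built (most plausibly by a cycloaddition like step 9) and redox steps follow A1.

Alternative 2: The cut breaks C4–C5 and C9–C10 and opens both rings to keto alkene β-keto ester A5, which already holds Cα, the aryl and isobutyl groups and C1. Forward, MeAlCl2 would activate the C4 methyl ketone, the E C5=C10 alkene would attack it, and the C10 cation would be captured by the enol carbon C9 to give A4.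
- In favour: C4 carbinol, C5 and C10 are formed in one step, so the two-step hydration of the chosen route (steps 10 and 11) is not needed. Here the alternative is better. Closing both rings in one operation equals the chosen key step.
- Against: A4 has no substituent at C7. The 2-hydroxypropan-2-yl group would have to be introduced next to the C8 ketone and the C8 oxygen and C9 ester then removed, several steps that the chosen route avoids because C7 and C11 come with the starting terpene.
- Against: C1 and Cα of A5 are acyclic and must both be made by reagent control and then direct the folding. The orientation of the complexed ketone decides C4, and an axial hydroxyl is not the obviously favoured outcome.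
- Against: a cationic cascade beside a trimethoxyarene risks Friedel–Crafts capture and Lewis acid sequestration.
- Comparison: equal in ring-forming power, better at C4, worse at C7, in stereocontrol of the open-chain precursor and in step economy.

Alternative 3: The cut is C3–C4 only. Ring A of the complete side-chain compound opens to iodo ketone A7, a ring B cyclohexane with the acetyl group on C5 and the chain C1(Cα)–C2–C3–I on the quaternary C10. Forward, SmI2 with HMPA would generate a nucleophilic C3 that adds to the C4 carbonyl and gives A6.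
- In favour: the carbinol is formed directly under neutral, chemoselective conditions that tolerate the arene and the silyl ether, which is better than the bromohydrin and tin hydride pair of the chosen route. A6 is the same compound as 24, so the last four steps would be shared, an equal point.
- Against: the step closes one ring and sets one stereocentre. The face of a freely rotating acetyl group decides C4, so the axial hydroxyl is not assured, and simple reduction of the iodide competes.
- Against: A7 requires the quaternary C10 with its correct relationship to C1, Cα, C5 and C7 to be built on a monocyclic ring. That is exactly the problem the cycloaddition solves in one step from a linear chain. HMPA is an added hazard.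
- Comparison: the chosen plan is preferred on step economy and on confidence in the ring fusion. The alternative is superior only in how the carbinol is made.

Key step: step 9

Remarks before the route:
- Convention: β is the face of the angular C10 methyl; bicyclic intermediates keep the locants of 14 in their names (C1 side chain, C4 and C8a methyl groups, C6 oxygenated isopropyl group).
- Correction: counted from the formyl carbon, the silyloxyisopropyl group of trienal 13 stands on C6 (6S), not C7. Only the 6-substituted chain maps onto C7 of the decalin, and (S)-limonene delivers this configuration.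
- Assumption: commercial (S)-(−)-limonene of high enantiomeric purity is used, because its stereocentre (later C7) controls all the others.

## Route

Step 1
Reactants: 1 (S)-(−)-limonene
Product: 2 (S)-(−)-α-terpineol, 2-[(1S)-4-methylcyclohex-3-en-1-yl]propan-2-ol
Conditions: Co(acac)2 (cat.), PhSiH3, O2 (1 atm), THF, rt
Reagents that add atoms: dioxygen (O=O)
Why: Mukaiyama hydration: hydrogen-atom transfer from a cobalt hydride reaches the unhindered 1,1-disubstituted alkene faster than the ring trisubstituted one, the tertiary radical is trapped by O2 and reduced to the Markovnikov alcohol. No bond to the stereocentre is touched and no carbocation forms that could racemise it.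

Step 2
Reactants: 2 (S)-(−)-α-terpineol
Product: 3 triethyl({2-[(1S)-4-methylcyclohex-3-en-1-yl]propan-2-yl}oxy)silane
Conditions: TESOTf, 2,6-lutidine, CH2Cl2, 0 °C
Reagents that add atoms: triethylsilyl trifluoromethanesulfonate (CC[Si](CC)(CC)OS(=O)(=O)C(F)(F)F)
Why: Silyl triflate with a hindered base silylates tertiary alcohols reliably. The ether prevents lactol formation and oxa-Michael addition in the carbonyl steps that follow.

Step 3
Reactants: 3 triethyl({2-[(1S)-4-methylcyclohex-3-en-1-yl]propan-2-yl}oxy)silane
Product: 5 (3S)-6-oxo-3-[2-(triethylsilyloxy)propan-2-yl]heptanal, via secondary ozonide 4 (not isolated)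
Conditions: O3, CH2Cl2, −78 °C; then PPh3, −78 °C → rt
Reagents that add atoms: ozone ([O-][O+]=O)
Why: Ozonolysis with reductive work-up; 3 holds a single C=C, so no choice between alkenes arises. The 1,6-keto aldehyde is used at once because it is prone to intramolecular aldol condensation.

Step 4
Reactants: 5 (3S)-6-oxo-3-[2-(triethylsilyloxy)propan-2-yl]heptanal; 6 2-(triphenylphosphoranylidene)propanal
Product: 7 (2E,5S)-2-methyl-8-oxo-5-[2-(triethylsilyloxy)propan-2-yl]non-2-enal
Conditions: toluene, 80 °C
Reagents that add atoms: none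
Why: Wittig reaction of a stabilised formyl ylide: it olefinates the aldehyde and leaves the methyl ketone alone. Reversible addition of stabilised ylides gives the E trisubstituted enal (chain trans to formyl).

Step 5
Reactants: 7 (2E,5S)-2-methyl-8-oxo-5-[2-(triethylsilyloxy)propan-2-yl]non-2-enal
Product: 8 (5S,7E)-8-methyl-5-[2-(triethylsilyloxy)propan-2-yl]deca-7,9-dien-2-one
Conditions: Ph3PCH3Br, n-BuLi, THF, 0 °C; then 7 (1.0 equiv), −78 → 0 °C
Reagents that add atoms: methyltriphenylphosphonium bromide (C[P+](c1ccccc1)(c1ccccc1)c1ccccc1.[Br-])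
Why: Wittig methylenation; at −78 °C one equivalent of the non-stabilised ylide should react with the aldehyde much faster than with the methyl ketone. No new geometry is created and the 7E alkene is kept.

Step 6
Reactants: 8 (5S,7E)-8-methyl-5-[2-(triethylsilyloxy)propan-2-yl]deca-7,9-dien-2-one; 9 triethyl phosphonoacetate
Product: 11 ethyl (2E,6S,8E)-3,9-dimethyl-6-[2-(triethylsilyloxy)propan-2-yl]undeca-2,8,10-trienoate, via sodium phosphonate carbanion 10 (not isolated)
Conditions: 9, NaH, THF, 0 °C; then 8, rt → 50 °C
Reagents that add atoms: none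
Why: Horner–Wadsworth–Emmons olefination of the methyl ketone; the reversible addition favours the E enoate (ester trans to the longer chain). The minor Z isomer should be removed by chromatography here or at 12.

Step 7
Reactants: 11 ethyl (2E,6S,8E)-3,9-dimethyl-6-[2-(triethylsilyloxy)propan-2-yl]undeca-2,8,10-trienoate
Product: 12 (2E,6S,8E)-3,9-dimethyl-6-[2-(triethylsilyloxy)propan-2-yl]undeca-2,8,10-trien-1-ol
Conditions: DIBAL-H, CH2Cl2, −78 °C; Rochelle salt work-up
Reagents that add atoms: none
Why: DIBAL-H reduces the conjugated ester to the allylic alcohol by 1,2-hydride delivery; diene and tertiary silyl ether are inert.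

Step 8
Reactants: 12 (2E,6S,8E)-3,9-dimethyl-6-[2-(triethylsilyloxy)propan-2-yl]undeca-2,8,10-trien-1-ol
Product: 13 (2E,6S,8E)-3,9-dimethyl-6-[2-(triethylsilyloxy)propan-2-yl]undeca-2,8,10-trienal
Conditions: MnO2, CH2Cl2, rt
Reagents that add atoms: none
Why: MnO2 oxidises the allylic alcohol selectively under neutral conditions, so the E geometry of the β-methyl enal and the silyl ether should be preserved.

Step 9
Reactants: 13 (2E,6S,8E)-3,9-dimethyl-6-[2-(triethylsilyloxy)propan-2-yl]undeca-2,8,10-trienal
Product: 14 (1S,4aR,6S,8aS)-4,8a-dimethyl-6-[2-(triethylsilyloxy)propan-2-yl]-1,2,4a,5,6,7,8,8a-octahydronaphthalene-1-carbaldehyde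
Conditions: Me2AlCl (1.5 equiv), CH2Cl2, −78 → −20 °C
Reagents that add atoms: none
Why: The step is a concerted, asynchronous normal-demand [4+2] cycloaddition of the aluminium-complexed (E)-enal C1=C10 with the tethered diene C2=C3–C4=C5; its closest known relative is the dialkylaluminium chloride-promoted intramolecular Diels–Alder reaction of (E)-deca-2,7,9-trienals to trans-fused octalins. Ring A closes as the new cyclohexene through the σ bonds C1–C2 and C5–C10 (the [4+2] mode itself), and ring B closes in the same transition state through C5–C10 across the four-carbon tether C6–C9, a six-membered closure in which bonding to the enal β-carbon C10 is the more advanced. C1 is set relative to C10 by suprafacial addition to the E alkene, which places the formyl group cis to the angular methyl. The C5/C10 trans fusion is set by the endo transition state, with the complexed formyl group under the diene, and Lewis acid coordination strengthens that preference. The absolute sense at C5 and C10 is set by C7: the tether folds as a chair with the bulky silyloxyisopropyl group equatorial, so one diene face is presented. The selectivities needed are endo over exo and one chair over the other; the E geometry of both reacting alkenes, the low temperature and the size of the C7 group should secure them. Me2AlCl is chosen because its methyl groups destroy adventitious acid, which protects diene and silyl ether, and the excess with warming to −20 °C answers the lower reactivity of the β-methyl dienophile.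

Step 10
Reactants: 14 (1S,4aR,6S,8aS)-4,8a-dimethyl-6-[2-(triethylsilyloxy)propan-2-yl]-1,2,4a,5,6,7,8,8a-octahydronaphthalene-1-carbaldehyde
Product: 16 (1S,3S,4S,4aS,6S,8aS)-3-bromo-4-hydroxy-4,8a-dimethyl-6-[2-(triethylsilyloxy)propan-2-yl]decahydronaphthalene-1-carbaldehyde, via bromonium ion 15 (not isolated)
Conditions: NBS, THF/H2O (4:1), 0 °C
Reagents that add atoms: N-bromosuccinimide (O=C1CCC(=O)N1Br); water (O)
Why: Bromohydrin formation under Fürst–Plattner control: the bromonium ion forms on the α face, away from the axial angular methyl, and water opens it at the tertiary C4 from the β face, which is both the Markovnikov and the trans-diaxial mode. This sets the axial C4–OH cis to the C10 methyl (and an axial C3–Br). No arene is present yet, so the alkene is the only π-nucleophile offered to NBS.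

Step 11
Reactants: 16 (1S,3S,4S,4aS,6S,8aS)-3-bromo-4-hydroxy-4,8a-dimethyl-6-[2-(triethylsilyloxy)propan-2-yl]decahydronaphthalene-1-carbaldehyde
Product: 17 (1S,4R,4aS,6S,8aS)-4-hydroxy-4,8a-dimethyl-6-[2-(triethylsilyloxy)propan-2-yl]decahydronaphthalene-1-carbaldehyde
Conditions: Bu3SnH, AIBN (cat.), PhH, 80 °C
Reagents that add atoms: none
Why: Radical chain dehalogenation: the secondary C3 radical takes hydrogen from Sn–H. The C4 carbinol and the aldehyde take no part, so C4 keeps its configuration.

Step 12
Reactants: 17 (1S,4R,4aS,6S,8aS)-4-hydroxy-4,8a-dimethyl-6-[2-(triethylsilyloxy)propan-2-yl]decahydronaphthalene-1-carbaldehyde; 18 1,3,5-trimethoxybenzene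
Product: 20 (1S,4R,4aS,6S,8aR)-1-[hydroxy(2,4,6-trimethoxyphenyl)methyl]-4,8a-dimethyl-6-[2-(triethylsilyloxy)propan-2-yl]decahydronaphthalen-4-ol (both Cα epimers), via 2,4,6-trimethoxyphenyllithium 19 (not isolated)
Conditions: 18 (3 equiv), n-BuLi, THF, 0 °C → rt; then 17, −78 → 0 °C
Reagents that add atoms: none
Why: Directed ortho-lithiation of 18 between two methoxy groups, then 1,2-addition of the aryllithium to the aldehyde; one equivalent is spent on the C4 hydroxyl. The new carbinol centre forms as a mixture, which does not matter because it is ionised in step 13.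

Step 13
Reactants: 20 (1S,4R,4aS,6S,8aR)-1-[hydroxy(2,4,6-trimethoxyphenyl)methyl]-4,8a-dimethyl-6-[2-(triethylsilyloxy)propan-2-yl]decahydronaphthalen-4-ol; 21 trimethyl(2-methylallyl)silane
Product: 23 (1R,4R,4aS,6S,8aR)-4,8a-dimethyl-1-[(1R)-3-methyl-1-(2,4,6-trimethoxyphenyl)but-3-en-1-yl]-6-[2-(triethylsilyloxy)propan-2-yl]decahydronaphthalen-4-ol, via benzylic cation 22 (not isolated)
Conditions: 21 (3 equiv), BF3·OEt2, CH2Cl2, −78 °C
Reagents that add atoms: none
Why: SN1 benzylic allylation of Hosomi–Sakurai type: BF3 ionises only the trimethoxybenzylic hydroxyl and the cation is captured by the allylsilane with loss of silicon. In the conformation that minimises 1,3-allylic strain the C1–H bond lies in the cation plane syn to the aryl ring, so C2 and the quaternary C10 flank the two faces, and attack anti to C10 sets Cα as R. The tertiary cyclohexanol and the tertiary silyl ether should not ionise at −78 °C.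

Step 14
Reactants: 23 (1R,4R,4aS,6S,8aR)-4,8a-dimethyl-1-[(1R)-3-methyl-1-(2,4,6-trimethoxyphenyl)but-3-en-1-yl]-6-[2-(triethylsilyloxy)propan-2-yl]decahydronaphthalen-4-ol
Product: 24 (1R,4R,4aS,6S,8aR)-4,8a-dimethyl-1-[(1R)-3-methyl-1-(2,4,6-trimethoxyphenyl)butyl]-6-[2-(triethylsilyloxy)propan-2-yl]decahydronaphthalen-4-ol
Conditions: H2 (1 atm), Pd/C, EtOAc, rt
Reagents that add atoms: none
Why: Heterogeneous hydrogenation of the only C=C, a 1,1-disubstituted alkene; no stereocentre is formed and no hydrogenolysable bond is present.

Step 15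
Reactants: 24 (1R,4R,4aS,6S,8aR)-4,8a-dimethyl-1-[(1R)-3-methyl-1-(2,4,6-trimethoxyphenyl)butyl]-6-[2-(triethylsilyloxy)propan-2-yl]decahydronaphthalen-4-ol
Product: 26 3-{(1R)-1-[(1R,4R,4aS,6S,8aR)-4-hydroxy-4,8a-dimethyl-6-[2-(triethylsilyloxy)propan-2-yl]decahydronaphthalen-1-yl]-3-methylbutyl}-2,4,6-trimethoxybenzaldehyde, via dilithiated arene 25 (not isolated)
Conditions: n-BuLi (2.5 equiv), TMEDA, THF, 0 °C → rt; then DMF, −78 °C → rt; aq. NH4Cl
Reagents that add atoms: N,N-dimethylformamide (CN(C)C=O)
Why: Directed ortho-metalation: after deprotonation of the C4 hydroxyl, n-BuLi/TMEDA removes a ring proton flanked by two methoxy groups and DMF formylates the aryllithium. The two ring positions are equivalent, so one aldehyde results.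

Step 16
Reactants: 26 3-{(1R)-1-[(1R,4R,4aS,6S,8aR)-4-hydroxy-4,8a-dimethyl-6-[2-(triethylsilyloxy)propan-2-yl]decahydronaphthalen-1-yl]-3-methylbutyl}-2,4,6-trimethoxybenzaldehyde
Product: 29 5-{(1R)-1-[(1R,4R,4aS,6S,8aR)-4-hydroxy-4,8a-dimethyl-6-[2-(triethylsilyloxy)propan-2-yl]decahydronaphthalen-1-yl]-3-methylbutyl}-2,4,6-trimethoxybenzene-1,3-dicarbaldehyde, via α-amino alkoxide 27 (not isolated), via ring-lithiated α-amino alkoxide 28 (not isolated)
Conditions: LiN(Me)CH2CH2NMe2 (2.2 equiv), THF, −20 °C; n-BuLi (3 equiv), −20 → 0 °C; DMF, −78 °C → rt; aq. NH4Cl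
Reagents that add atoms: N,N-dimethylformamide (CN(C)C=O)
Why: The lithium amide adds to the formyl group and masks it as an α-amino alkoxide, so n-BuLi can remove the last ring proton (again between two methoxy groups) without attacking the carbonyl; DMF formylates and aqueous work-up releases both aldehydes. This known in situ protection for lithiation of aryl aldehydes avoids the acidic Rieche or Vilsmeier conditions that the tertiary carbinols would not survive.

Step 17
Reactants: 29 5-{(1R)-1-[(1R,4R,4aS,6S,8aR)-4-hydroxy-4,8a-dimethyl-6-[2-(triethylsilyloxy)propan-2-yl]decahydronaphthalen-1-yl]-3-methylbutyl}-2,4,6-trimethoxybenzene-1,3-dicarbaldehyde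
Product: 30 5-{(1R)-1-[(1R,4R,4aS,6S,8aR)-4-hydroxy-6-(2-hydroxypropan-2-yl)-4,8a-dimethyldecahydronaphthalen-1-yl]-3-methylbutyl}-2,4,6-trimethoxybenzene-1,3-dicarbaldehyde
Conditions: TBAF, THF, rt → 50 °C
Reagents that add atoms: none
Why: Fluoride cleaves the Si–O bond of the tertiary silyl ether under non-acidic conditions. The aryl aldehydes have no α-hydrogen and the carbinols are not ionised.

Step 18
Reactants: 30 5-{(1R)-1-[(1R,4R,4aS,6S,8aR)-4-hydroxy-6-(2-hydroxypropan-2-yl)-4,8a-dimethyldecahydronaphthalen-1-yl]-3-methylbutyl}-2,4,6-trimethoxybenzene-1,3-dicarbaldehyde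
Product: 31 5-{(1R)-1-[(1R,4R,4aS,6S,8aR)-4-hydroxy-6-(2-hydroxypropan-2-yl)-4,8a-dimethyldecahydronaphthalen-1-yl]-3-methylbutyl}-2,4,6-trihydroxybenzene-1,3-dicarbaldehyde (CNP0409870.6)
Conditions: NaSEt (excess), DMF, 110 °C; then aq. HCl
Reagents that add atoms: none
Why: SN2 O-demethylation by ethanethiolate in a dipolar aprotic solvent: every methoxy group is ortho to a formyl group, so each aryloxide is a vinylogous carboxylate and a good leaving group. The conditions are non-acidic and so compatible with both tertiary alcohols; acidification liberates the triphenol.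

## Compound list

1 | (S)-(−)-limonene, (4S)-1-methyl-4-(prop-1-en-2-yl)cyclohex-1-ene | CC1=CC[C@H](CC1)C(C)=C | starting material
2 | (S)-(−)-α-terpineol, 2-[(1S)-4-methylcyclohex-3-en-1-yl]propan-2-ol | CC1=CC[C@H](CC1)C(C)(C)O | intermediate
3 | triethyl({2-[(1S)-4-methylcyclohex-3-en-1-yl]propan-2-yl}oxy)silane | CC1=CC[C@H](CC1)C(C)(C)O[Si](CC)(CC)CC | intermediate
4 | secondary ozonide of 3, 1-methyl-4-[2-(triethylsilyloxy)propan-2-yl]-7,8,9-trioxabicyclo[4.2.1]nonane (ring CH as in 3; not isolated) | CC12CC[C@@H](CC(O1)OO2)C(C)(C)O[Si](CC)(CC)CC | intermediate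
5 | (3S)-6-oxo-3-[2-(triethylsilyloxy)propan-2-yl]heptanal | CC(=O)CC[C@@H](CC=O)C(C)(C)O[Si](CC)(CC)CC | intermediate
6 | 2-(triphenylphosphoranylidene)propanal | CC(C=O)=P(c1ccccc1)(c1ccccc1)c1ccccc1 | starting material
7 | (2E,5S)-2-methyl-8-oxo-5-[2-(triethylsilyloxy)propan-2-yl]non-2-enal | CC(=O)CC[C@@H](C/C=C(\C)C=O)C(C)(C)O[Si](CC)(CC)CC | intermediate
8 | (5S,7E)-8-methyl-5-[2-(triethylsilyloxy)propan-2-yl]deca-7,9-dien-2-one | CC(=O)CC[C@@H](C/C=C(\C)C=C)C(C)(C)O[Si](CC)(CC)CC | intermediate
9 | triethyl phosphonoacetate | CCOC(=O)CP(=O)(OCC)OCC | starting material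
10 | sodium salt of the carbanion of 9 (not isolated) | CCOC(=O)[CH-]P(=O)(OCC)OCC.[Na+] | intermediate
11 | ethyl (2E,6S,8E)-3,9-dimethyl-6-[2-(triethylsilyloxy)propan-2-yl]undeca-2,8,10-trienoate | CCOC(=O)/C=C(\C)CC[C@@H](C/C=C(\C)C=C)C(C)(C)O[Si](CC)(CC)CC | intermediate
12 | (2E,6S,8E)-3,9-dimethyl-6-[2-(triethylsilyloxy)propan-2-yl]undeca-2,8,10-trien-1-ol | OC/C=C(\C)CC[C@@H](C/C=C(\C)C=C)C(C)(C)O[Si](CC)(CC)CC | intermediate
13 | (2E,6S,8E)-3,9-dimethyl-6-[2-(triethylsilyloxy)propan-2-yl]undeca-2,8,10-trienal | C=C/C(C)=C/C[C@@H](C(C)(C)O[Si](CC)(CC)CC)CC/C(C)=C/C=O | intermediate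
14 | (1S,4aR,6S,8aS)-4,8a-dimethyl-6-[2-(triethylsilyloxy)propan-2-yl]-1,2,4a,5,6,7,8,8a-octahydronaphthalene-1-carbaldehyde | O=C[C@H]1CC=C(C)[C@H]2C[C@@H](C(C)(C)O[Si](CC)(CC)CC)CC[C@]12C | intermediate
15 | 3α,4α-bromonium ion of 14 (not isolated) | O=C[C@H]1C[C@@H]2[Br+][C@]2(C)[C@H]3C[C@@H](C(C)(C)O[Si](CC)(CC)CC)CC[C@]13C | intermediate
16 | (1S,3S,4S,4aS,6S,8aS)-3-bromo-4-hydroxy-4,8a-dimethyl-6-[2-(triethylsilyloxy)propan-2-yl]decahydronaphthalene-1-carbaldehyde | O=C[C@H]1C[C@H](Br)[C@@](C)(O)[C@H]2C[C@@H](C(C)(C)O[Si](CC)(CC)CC)CC[C@]12C | intermediate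
17 | (1S,4R,4aS,6S,8aS)-4-hydroxy-4,8a-dimethyl-6-[2-(triethylsilyloxy)propan-2-yl]decahydronaphthalene-1-carbaldehyde | O=C[C@H]1CC[C@@](C)(O)[C@H]2C[C@@H](C(C)(C)O[Si](CC)(CC)CC)CC[C@]12C | intermediate
18 | 1,3,5-trimethoxybenzene | COc1cc(OC)cc(OC)c1 | starting material
19 | 2,4,6-trimethoxyphenyllithium (not isolated) | [Li]c1c(OC)cc(OC)cc1OC | intermediate
20 | (1S,4R,4aS,6S,8aR)-1-[hydroxy(2,4,6-trimethoxyphenyl)methyl]-4,8a-dimethyl-6-[2-(triethylsilyloxy)propan-2-yl]decahydronaphthalen-4-ol (both Cα epimers) | COc1cc(OC)c(C(O)[C@H]2CC[C@@](C)(O)[C@H]3C[C@@H](C(C)(C)O[Si](CC)(CC)CC)CC[C@]23C)c(OC)c1 | intermediate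
21 | trimethyl(2-methylallyl)silane | CC(=C)C[Si](C)(C)C | starting material
22 | 2,4,6-trimethoxybenzylic cation from 20 (not isolated) | COc1cc(OC)c([CH+][C@H]2CC[C@@](C)(O)[C@H]3C[C@@H](C(C)(C)O[Si](CC)(CC)CC)CC[C@]23C)c(OC)c1 | intermediate
23 | (1R,4R,4aS,6S,8aR)-4,8a-dimethyl-1-[(1R)-3-methyl-1-(2,4,6-trimethoxyphenyl)but-3-en-1-yl]-6-[2-(triethylsilyloxy)propan-2-yl]decahydronaphthalen-4-ol | CC(=C)C[C@@H](c1c(OC)cc(OC)cc1OC)[C@H]1CC[C@@](C)(O)[C@H]2C[C@@H](C(C)(C)O[Si](CC)(CC)CC)CC[C@]12C | intermediate
24 | (1R,4R,4aS,6S,8aR)-4,8a-dimethyl-1-[(1R)-3-methyl-1-(2,4,6-trimethoxyphenyl)butyl]-6-[2-(triethylsilyloxy)propan-2-yl]decahydronaphthalen-4-ol | CC(C)C[C@@H](c1c(OC)cc(OC)cc1OC)[C@H]1CC[C@@](C)(O)[C@H]2C[C@@H](C(C)(C)O[Si](CC)(CC)CC)CC[C@]12C | intermediate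
25 | lithium alkoxide of 24 lithiated at ring position 3' (not isolated) | CC(C)C[C@@H](c1c(OC)c([Li])c(OC)cc1OC)[C@H]1CC[C@@](C)(O[Li])[C@H]2C[C@@H](C(C)(C)O[Si](CC)(CC)CC)CC[C@]12C | intermediate
26 | 3-{(1R)-1-[(1R,4R,4aS,6S,8aR)-4-hydroxy-4,8a-dimethyl-6-[2-(triethylsilyloxy)propan-2-yl]decahydronaphthalen-1-yl]-3-methylbutyl}-2,4,6-trimethoxybenzaldehyde | CC(C)C[C@@H](c1c(OC)c(C=O)c(OC)cc1OC)[C@H]1CC[C@@](C)(O)[C@H]2C[C@@H](C(C)(C)O[Si](CC)(CC)CC)CC[C@]12C | intermediate
27 | dilithium α-amino alkoxide of 26 (formyl group masked by the diamide; not isolated) | CC(C)C[C@@H](c1c(OC)c(C(O[Li])N(C)CCN(C)C)c(OC)cc1OC)[C@H]1CC[C@@](C)(O[Li])[C@H]2C[C@@H](C(C)(C)O[Si](CC)(CC)CC)CC[C@]12C | intermediate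
28 | 27 lithiated at ring position 5' (not isolated) | CC(C)C[C@@H](c1c(OC)c(C(O[Li])N(C)CCN(C)C)c(OC)c([Li])c1OC)[C@H]1CC[C@@](C)(O[Li])[C@H]2C[C@@H](C(C)(C)O[Si](CC)(CC)CC)CC[C@]12C | intermediate
29 | 5-{(1R)-1-[(1R,4R,4aS,6S,8aR)-4-hydroxy-4,8a-dimethyl-6-[2-(triethylsilyloxy)propan-2-yl]decahydronaphthalen-1-yl]-3-methylbutyl}-2,4,6-trimethoxybenzene-1,3-dicarbaldehyde | CC(C)C[C@@H](c1c(OC)c(C=O)c(OC)c(C=O)c1OC)[C@H]1CC[C@@](C)(O)[C@H]2C[C@@H](C(C)(C)O[Si](CC)(CC)CC)CC[C@]12C | intermediate
30 | 5-{(1R)-1-[(1R,4R,4aS,6S,8aR)-4-hydroxy-6-(2-hydroxypropan-2-yl)-4,8a-dimethyldecahydronaphthalen-1-yl]-3-methylbutyl}-2,4,6-trimethoxybenzene-1,3-dicarbaldehyde | CC(C)C[C@@H](c1c(OC)c(C=O)c(OC)c(C=O)c1OC)[C@H]1CC[C@@](C)(O)[C@H]2C[C@@H](C(C)(C)O)CC[C@]12C | intermediate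
31 | 5-{(1R)-1-[(1R,4R,4aS,6S,8aR)-4-hydroxy-6-(2-hydroxypropan-2-yl)-4,8a-dimethyldecahydronaphthalen-1-yl]-3-methylbutyl}-2,4,6-trihydroxybenzene-1,3-dicarbaldehyde (CNP0409870.6) | CC(C)C[C@@H](c1c(O)c(C=O)c(O)c(C=O)c1O)[C@H]1CC[C@@](C)(O)[C@H]2C[C@@H](C(C)(C)O)CC[C@]12C | target

## Step count and risk

Total: 18 steps. Longest linear sequence: 18 steps from 1 (6, 9, 18 and 21 are commercial partners).

Least certain steps, each with one fallback:

Step 9 (key step). The likely problem is a slow cycloaddition of the β,β-disubstituted enal. During it, Lewis-acid-induced E/Z isomerisation of the dienophile or cationic oligomerisation of the diene would erode yield and the C1/C10 relationship, and a weaker endo preference would give cis-fused material. The fallback sets out from ester 11 and returns at 14. Hydrolysis (LiOH) would give the trienoic acid F1. Coupling with oxazolidin-2-one through the pivaloyl mixed anhydride would give the N-acyl oxazolidinone F2. Its Me2AlCl-promoted intramolecular Diels–Alder reaction uses a two-point-bound, more electrophilic and geometrically stable dienophile and should give the trans-fused imide F3. LiBH4 would cleave this to the primary alcohol F4, and Dess–Martin oxidation would give 14.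

Step 13. The likely problem is insufficient facial discrimination at the benzylic cation; loss of a proton toward C1 or reversible capture by the C4 hydroxyl could also occur. The fallback sets out from 20 and returns at 24. Oxidation of the benzylic alcohol (Dess–Martin periodinane) would give the aryl ketone F5. Addition of isobutyllithium with CeCl3 would give the tertiary benzylic alcohol F6. Ionic reduction (Et3SiH, BF3·OEt2, CH2Cl2, −78 °C) would then deliver hydride to the fully substituted cation. Hydride takes the position that the carbon nucleophile takes in step 13, so this sequence should favour the opposite Cα epimer. It is held for the case that the allylation is unselective or favours the wrong one.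

Step 18. The likely problem is stalling after one or two cleavages as negative charge accumulates on the ring, together with reversible thiolate addition to the formyl groups or ipso attack. The fallback sets out from 29 and returns at 31. Chelation-assisted dealkylation with MgI2·OEt2 (toluene/Et2O, 60–80 °C) binds each formyl oxygen with its ortho methoxy group and lets iodide remove the methyl, which builds up no free phenoxide charge. With the C11 silyl ether still in place this would give the silylated triphenol F7, and TBAF would then give 31.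

Step 16. The likely problem is incomplete lithiation at the last, crowded ring position, or collapse of the α-amino alkoxide followed by butyl addition to the aldehyde. The fallback sets out from 26 and returns at 29. Condensation with N,N′-dimethylethane-1,2-diamine (toluene, MgSO4) would give the isolable imidazolidine F8, which is stable to alkyllithiums. Lithiation (s-BuLi, TMEDA) and DMF would give the formyl imidazolidine F9, and dilute aqueous oxalic acid would release 29.

Step 6. The likely problem is incomplete E selectivity in the olefination of a methyl ketone; residual Z isomer would pass into step 9 and lead to the C1 epimer. The fallback sets out from 8 and returns at 11. One-pot enol phosphate formation and elimination (LDA; ClP(O)(OEt)2; LDA) would give the terminal alkyne F10. Zirconium-catalysed carboalumination (Me3Al, Cp2ZrCl2) with an ethyl chloroformate quench adds methyl and the ester carbon syn, which should give 11 as the E isomer only.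

## Further compounds

F1 | step 9 | (2E,6S,8E)-3,9-dimethyl-6-[2-(triethylsilyloxy)propan-2-yl]undeca-2,8,10-trienoic acid | OC(=O)/C=C(\C)CC[C@@H](C/C=C(\C)C=C)C(C)(C)O[Si](CC)(CC)CC
F2 | step 9 | 3-[(2E,6S,8E)-3,9-dimethyl-6-[2-(triethylsilyloxy)propan-2-yl]undeca-2,8,10-trienoyl]-1,3-oxazolidin-2-one | O=C1OCCN1C(=O)/C=C(\C)CC[C@@H](C/C=C(\C)C=C)C(C)(C)O[Si](CC)(CC)CC
F3 | step 9 | 3-{[(1S,4aR,6S,8aS)-4,8a-dimethyl-6-[2-(triethylsilyloxy)propan-2-yl]-1,2,4a,5,6,7,8,8a-octahydronaphthalen-1-yl]carbonyl}-1,3-oxazolidin-2-one | O=C1OCCN1C(=O)[C@H]1CC=C(C)[C@H]2C[C@@H](C(C)(C)O[Si](CC)(CC)CC)CC[C@]12C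
F4 | step 9 | [(1S,4aR,6S,8aS)-4,8a-dimethyl-6-[2-(triethylsilyloxy)propan-2-yl]-1,2,4a,5,6,7,8,8a-octahydronaphthalen-1-yl]methanol | OC[C@H]1CC=C(C)[C@H]2C[C@@H](C(C)(C)O[Si](CC)(CC)CC)CC[C@]12C
F5 | step 13 | [(1S,4R,4aS,6S,8aS)-4-hydroxy-4,8a-dimethyl-6-[2-(triethylsilyloxy)propan-2-yl]decahydronaphthalen-1-yl](2,4,6-trimethoxyphenyl)methanone | COc1cc(OC)c(C(=O)[C@H]2CC[C@@](C)(O)[C@H]3C[C@@H](C(C)(C)O[Si](CC)(CC)CC)CC[C@]23C)c(OC)c1
F6 | step 13 | tertiary benzylic alcohol from F5 and isobutyllithium (Cα epimers), 1-[1-hydroxy-3-methyl-1-(2,4,6-trimethoxyphenyl)butyl] analogue of 24 | CC(C)CC(O)(c1c(OC)cc(OC)cc1OC)[C@H]1CC[C@@](C)(O)[C@H]2C[C@@H](C(C)(C)O[Si](CC)(CC)CC)CC[C@]12C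
F7 | step 18 | 11-O-triethylsilyl ether of 31 | CC(C)C[C@@H](c1c(O)c(C=O)c(O)c(C=O)c1O)[C@H]1CC[C@@](C)(O)[C@H]2C[C@@H](C(C)(C)O[Si](CC)(CC)CC)CC[C@]12C
F8 | step 16 | 1,3-dimethylimidazolidin-2-yl derivative of 26 (aminal of the formyl group) | CC(C)C[C@@H](c1c(OC)c(C3N(C)CCN3C)c(OC)cc1OC)[C@H]1CC[C@@](C)(O)[C@H]2C[C@@H](C(C)(C)O[Si](CC)(CC)CC)CC[C@]12C
F9 | step 16 | F8 formylated at the remaining ring position | CC(C)C[C@@H](c1c(OC)c(C3N(C)CCN3C)c(OC)c(C=O)c1OC)[C@H]1CC[C@@](C)(O)[C@H]2C[C@@H](C(C)(C)O[Si](CC)(CC)CC)CC[C@]12C
F10 | step 6 | triethyl{[2-[(5S,7E)-8-methyldeca-7,9-dien-1-yn-5-yl]propan-2-yl]oxy}silane | C#CCC[C@@H](C/C=C(\C)C=C)C(C)(C)O[Si](CC)(CC)CC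
A1 | alternative 1 | dimethyl 2,4,6-trihydroxy-5-[side chain of 31 with both carbinols as triethylsilyl ethers]benzene-1,3-dicarboxylate | CC(C)C[C@@H](c1c(O)c(C(=O)OC)c(O)c(C(=O)OC)c1O)[C@H]1CC[C@@](C)(O[Si](CC)(CC)CC)[C@H]2C[C@@H](C(C)(C)O[Si](CC)(CC)CC)CC[C@]12C
A2 | alternative 1 | Cα-substituted malonyl dichloride (bis-silyl ether) | CC(C)C[C@@H](C(C(=O)Cl)C(=O)Cl)[C@H]1CC[C@@](C)(O[Si](CC)(CC)CC)[C@H]2C[C@@H](C(C)(C)O[Si](CC)(CC)CC)CC[C@]12C
A3 | alternative 1 | dimethyl 3-oxopentanedioate | COC(=O)CC(=O)CC(=O)OC
A4 | alternative 2 | methyl 5-hydroxy-5,8a-dimethyl-8-[(1R)-3-methyl-1-(2,4,6-trimethoxyphenyl)butyl]-2-oxodecahydronaphthalene-1-carboxylate (configuration as in the SMILES) | CC(C)C[C@@H](c1c(OC)cc(OC)cc1OC)[C@H]1CC[C@@](C)(O)[C@H]2CCC(=O)[C@@H](C(=O)OC)[C@]12C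
A5 | alternative 2 | methyl (6E,8R)-7-methyl-8-[(1R)-3-methyl-1-(2,4,6-trimethoxyphenyl)butyl]-3,11-dioxododec-6-enoate | CC(C)C[C@@H](c1c(OC)cc(OC)cc1OC)[C@@H](CCC(C)=O)/C(C)=C/CCC(=O)CC(=O)OC
A6 | alternative 3 | trimethyl ether of the des-formyl target with C11 silyl ether (identical with 24) | CC(C)C[C@@H](c1c(OC)cc(OC)cc1OC)[C@H]1CC[C@@](C)(O)[C@H]2C[C@@H](C(C)(C)O[Si](CC)(CC)CC)CC[C@]12C
A7 | alternative 3 | iodo ketone: 1-acetyl-2-methyl-2-[3-iodo-1-(1-aryl-3-methylbutyl)propyl]-5-[2-(triethylsilyloxy)propan-2-yl]cyclohexane with the configurations of 24 | CC(C)C[C@@H](c1c(OC)cc(OC)cc1OC)[C@@H](CCI)[C@@]1(C)CC[C@H](C(C)(C)O[Si](CC)(CC)CC)C[C@@H]1C(C)=O
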